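## Plan

- **Cuts.** The two ester C–O bonds (C1‑CH2–O and C3–O) are cut first, giving a cyclopentane diol and two copies of one oleoside-type acid. Each (3S,4E)-4-formyl-3-(2-oxoethyl)hex-4-enoyl arm is traced to the glucosidic dihydropyran methyl ester of oleuropein. The ring bond C1–C2 is traced to a 1,2-shift in a six-membered α-diazo enone.
- **Enabling feature.** With the cyclopentane numbered C1 (CH2O-acyl), C2 (CH3), C3 (O-acyl), C4 (CH2), C5 (CH(CH2OH)2), its ten core carbons are those of carvone. Carvone's carbonyl carbon is pushed out of the ring to become the CH2O carbon on C1, carvone C6 becomes C1, and the isopropenyl group becomes CH(CH2OH)2.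
- **Forward order.** Oxygenation of the isopropenyl methyl, diazo transfer at the only α‑CH2, and Wolff ring contraction, in which the single ring of the target arises. Then hydroboration of both alkenes, C3 ketone, equilibration and two reductions. Finally double Mitsunobu esterification with the sugar-silylated oleoside acid, Krapcho-type unmasking of the four aldehydes, and desilylation.
- **Stereochemistry.** C5 comes unchanged from (R)-carvone. C1 and C2 are set thermodynamically (all-trans) at the γ-keto ester. C3 is set by LiBH(s-Bu)3 attack anti to the C2 methyl and then inverted in the Mitsunobu step. The acyl stereocentre and the E-ethylidene come from oleuropein; the CH(CH2OH)2 carbon is not stereogenic. Target in this numbering: C1 S, C2 R, C3 R, C5 R.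

Key step: step 7

Remark: "up" means the ring face carrying the C5 side chain. Compounds 10–14 are drawn as the diastereomers expected to predominate; their C1–C3 configurations are not relied on, because C3 is oxidised in step 10 and C1/C2 are equilibrated in step 11, so minor epimers are carried along and converge on 15.

## Route

Step 1
Reactants: 1 (R)-(−)-carvone
Product: 2 (5R)-5-(3-chloroprop-1-en-2-yl)-2-methylcyclohex-2-en-1-one (10-chlorocarvone)
Conditions: Ca(OCl)2, CO2 (solid), CH2Cl2/H2O, 0 °C to rt
Reagents that add atoms: calcium hypochlorite (delivers Cl as HOCl), [Ca+2].[O-]Cl.[O-]Cl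
Why: Ene-type allylic chlorination by HOCl should attack only the electron-rich 1,1-disubstituted alkene (the enone alkene is deactivated) and shift the double bond to the 2-(chloromethyl)vinyl group, leaving C5 untouched.

Step 2
Reactants: 2 10-chlorocarvone
Product: 3 (5R)-5-(3-acetoxyprop-1-en-2-yl)-2-methylcyclohex-2-en-1-one (10-acetoxycarvone)
Conditions: KOAc, n-Bu4NI (cat.), DMF, 60 °C
Reagents that add atoms: potassium acetate, CC(=O)[O-].[K+]
Why: SN2 displacement of a primary allylic chloride by acetate under iodide catalysis is a standard substitution and involves no stereocentre.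

Step 3
Reactants: 3 10-acetoxycarvone
Product: 4 (5R)-5-(3-hydroxyprop-1-en-2-yl)-2-methylcyclohex-2-en-1-one (10-hydroxycarvone)
Conditions: LiOH, THF/H2O, 0 °C
Reagents that add atoms: none
Why: Mild ester saponification frees the allylic alcohol; C5 is beta to the carbonyl and cannot epimerise by enolisation.

Step 4
Reactants: 4 10-hydroxycarvone
Product: 5 (5R)-5-[3-(tert-butyldimethylsilyloxy)prop-1-en-2-yl]-2-methylcyclohex-2-en-1-one
Conditions: TBSCl, imidazole, CH2Cl2, rt
Reagents that add atoms: tert-butyldimethylsilyl chloride, CC(C)(C)[Si](C)(C)Cl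
Why: Standard silylation of a primary alcohol gives an ether that tolerates amide base, diazo transfer, photolysis and borane.

Step 5
Reactants: 5 silyl ether of 10-hydroxycarvone
Product: 6 6-(trifluoroacetyl) derivative of 5 (C5 as in 5; C6 epimers and enol form)
Conditions: LiN(SiMe3)2, THF, −78 °C; CF3CO2CH2CF3, −78 °C; aq. HCl work-up; crude used directly
Reagents that add atoms: 2,2,2-trifluoroethyl trifluoroacetate, FC(F)(F)COC(=O)C(F)(F)F
Why: Kinetic deprotonation occurs at C6, the only sp3 α-carbon, and Claisen-type C-acylation with the activated trifluoroacetate gives the β-diketone needed for diazo transfer.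

Step 6
Reactants: 6 trifluoroacetyl ketone
Product: 7 6-diazo-5-[3-(tert-butyldimethylsilyloxy)prop-1-en-2-yl]-2-methylcyclohex-2-en-1-one (C5 configuration retained)
Conditions: 4-acetamidobenzenesulfonyl azide, Et3N, H2O (1 equiv), MeCN, rt
Reagents that add atoms: 4-acetamidobenzenesulfonyl azide, CC(=O)Nc1ccc(cc1)S(=O)(=O)N=[N+]=[N-]
Why: Detrifluoroacetylative (Regitz-type) diazo transfer: the diketone enolate adds to the sulfonyl azide and the adduct fragments, passing the trifluoroacetyl group to the sulfonamide and leaving the α′-diazo enone.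

Step 7
Reactants: 7 α′-diazo enone; 8 methanol
Product: 10 methyl 2-methyl-5-[3-(tert-butyldimethylsilyloxy)prop-1-en-2-yl]cyclopent-2-ene-1-carboxylate (ester at C1 up, 1,5-cis; C5 as in carvone), via alkenyl ketene 9 (not isolated)
Conditions: hν (medium-pressure Hg lamp, Pyrex filter), degassed MeOH, 0–10 °C
Reagents that add atoms: methanol (8), CO
Why: Excitation expels N2 and, in a Wolff rearrangement, the alkenyl carbon C2 shifts from the carbonyl carbon to the former diazo carbon (the future C1), so the old carbonyl carbon leaves the ring as the ketene carbon of 9, which adds methanol to give an ester dienol that ketonises. The closest known reaction type is the photochemical Wolff ring contraction of cyclic α-diazo ketones in an alcohol, including α′-diazo enones made by detrifluoroacetylative diazo transfer. The cyclopentene ring (C1–C5) is closed by this 1,2-shift inside the six-membered ring, that is by forming C1–C2 as a ring contraction and not by an end-to-end cyclisation. The new stereocentre C1 is set when the dienol is protonated at its α-carbon from the face opposite the C5 side chain, which should favour the 1,5-cis ester; the 1,5-trans epimer may accompany it, and neither outcome is relied on because C1 is re-equilibrated in step 11. The step needs exclusive migration of C2, retention at C5 and α- rather than γ-protonation: C2 is the only other substituent on the acyl carbon, C5 is a bystander, and kinetic ketonisation of dienols in neutral methanol occurs at the α-carbon, keeping the alkene at C2=C3.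

Step 8
Reactants: 10 cyclopentene ester
Product: 12 methyl 3-hydroxy-5-[1-hydroxy-3-(tert-butyldimethylsilyloxy)propan-2-yl]-2-methylcyclopentane-1-carboxylate (ester up, CH3 up, C3 OH down; both epimers at the side-chain CH), via bis(alkylborane) 11 (not isolated)
Conditions: BH3·THF, THF, 0 °C to rt; then NaBO3·4H2O, H2O, rt
Reagents that add atoms: sodium perborate tetrahydrate, [Na+].[O-]OB=O.O.O.O.O
Why: Hydroboration–oxidation places boron on the less substituted carbon of each alkene (the terminal CH2 and ring C3, syn to the new C2–H and anti to the C1/C5 substituents), and perborate oxidises C–B with retention without saponifying the ester.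

Step 9
Reactants: 12 diol
Product: 13 methyl 5-[1,3-bis(tert-butyldimethylsilyloxy)propan-2-yl]-3-hydroxy-2-methylcyclopentane-1-carboxylate (ester up, CH3 up, OH down)
Conditions: TBSCl (1.1 equiv), imidazole, CH2Cl2, 0 °C
Reagents that add atoms: tert-butyldimethylsilyl chloride, CC(C)(C)[Si](C)(C)Cl
Why: Selective silylation of the primary over the hindered secondary alcohol makes the side chain the symmetric CH(CH2OSi)2 unit (no stereocentre) and blocks lactonisation of the primary alcohol onto the C1 ester.

Step 10
Reactants: 13 secondary alcohol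
Product: 14 methyl 5-[1,3-bis(tert-butyldimethylsilyloxy)propan-2-yl]-2-methyl-3-oxocyclopentane-1-carboxylate (all-cis: ester up, CH3 up)
Conditions: Dess–Martin periodinane, CH2Cl2, rt
Reagents that add atoms: none
Why: Dess–Martin oxidation converts the secondary alcohol to the ketone under near-neutral conditions that leave silyl ethers and the ester untouched.

Step 11
Reactants: 14 all-cis keto ester
Product: 15 all-trans keto ester (same constitution; ester at C1 down, CH3 at C2 up, side chain at C5 up)
Conditions: NaOMe (cat.), MeOH, rt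
Reagents that add atoms: none
Why: Base-mediated epimerisation through the ester enolate (C1) and the ketone enolate (C2) should drive the ring to the thermodynamic 1,2-trans/1,5-trans arrangement, while C5, beta to both carbonyls, cannot enolise.

Step 12
Reactants: 15 all-trans keto ester
Product: 16 methyl 5-[1,3-bis(tert-butyldimethylsilyloxy)propan-2-yl]-3-hydroxy-2-methylcyclopentane-1-carboxylate (ester down, CH3 up, C3 OH up, cis to CH3)
Conditions: LiBH(s-Bu)3, THF, −78 °C; then H2O
Reagents that add atoms: none
Why: The bulky hydride should attack the cyclopentanone from the face opposite the adjacent C2 methyl and the C5 side chain, giving the C3 alcohol cis to the methyl, and it does not reduce the ester at −78 °C.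

Step 13
Reactants: 16 hydroxy ester
Product: 17 diol: C1 CH2OH down, C2 CH3 up, C3 OH up, C5 CH(CH2OTBS)2 up
Conditions: LiAlH4, THF, 0 °C; then H2O, aq. NaOH
Reagents that add atoms: none
Why: LiAlH4 reduces the methyl ester to the primary alcohol without touching the silyl ethers or any stereocentre.

Step 14
Reactants: 18 oleuropein
Product: 19 oleoside 11-methyl ester (free C7 carboxylic acid, β-D-glucoside, E-ethylidene)
Conditions: LiOH (aq.), THF/H2O, argon, 0 °C to rt; then aq. HCl to pH 3
Reagents that add atoms: lithium hydroxide, [Li+].[OH-]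
Why: Saponification should cleave only the saturated C7 ester, because the C11 methyl ester is a vinylogous carbonate (β-alkoxyacrylate) and far less electrophilic; exclusion of air protects the catechol leaving group.

Step 15
Reactants: 19 oleoside 11-methyl ester
Product: 21 2′,3′,4′,6′-tetra-O-triethylsilyl oleoside 11-methyl ester (free C7 acid), via triethylsilyl ester 20 (not isolated)
Conditions: Et3SiCl, imidazole, DMAP (cat.), DMF, 0 °C to rt; then THF/H2O (pH 7 buffer), rt
Reagents that add atoms: triethylsilyl chloride, CC[Si](Cl)(CC)CC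
Why: Exhaustive silylation masks the four sugar hydroxyls, and the much more labile silyl ester is hydrolysed selectively by water, leaving the acid ready for Mitsunobu coupling.

Step 16
Reactants: 17 diol; 21 silylated oleoside acid (2.6 equiv)
Product: 22 bis-ester: the C1 CH2O and the C3 oxygen (now down, trans to the C2 CH3) each carry the C7 acyl group of tetra-O-triethylsilyl oleoside 11-methyl ester; C5 CH(CH2OTBS)2
Conditions: PPh3, DIAD, toluene/THF, 0 °C to rt
Reagents that add atoms: none
Why: In this Mitsunobu esterification both alcohols are activated as alkoxyphosphonium ions and displaced by the carboxylate of 21, the primary one without stereochemical consequence and the secondary C3 centre by SN2 with inversion, which puts the acyloxy group trans to the C2 methyl.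

Step 17
Reactants: 22 bis-ester
Product: 23 bis[(3S,4E)-4-formyl-3-(2-oxoethyl)hex-4-enoate] of diol core, still as the bis(tert-butyldimethylsilyl) ether
Conditions: NaCl, DMSO/H2O, 150 °C, argon
Reagents that add atoms: water, O
Why: Krapcho-type demethoxycarbonylation cascade known for oleuropein-type oleoside esters: chloride demethylates each vinylogous carbonate, hydration of the enol ether opens the dihydropyran, the sugar hemiacetal is expelled and the β-formyl carboxylate loses CO2, leaving the E-enal and the saturated aldehyde with the allylic stereocentre untouched.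

Step 18
Reactants: 23 bis-silyl ether
Product: 24 target diester dialdehyde with free CH(CH2OH)2
Conditions: HF·pyridine, pyridine, THF, 0 °C to rt
Reagents that add atoms: none
Why: Buffered fluoride cleavage of the two primary silyl ethers is a standard deprotection that should leave the esters, aldehydes and enals intact.

## Compound list

1 | (R)-(−)-carvone | CC1=CC[C@H](CC1=O)C(C)=C | starting material
2 | 10-chlorocarvone | CC1=CC[C@H](CC1=O)C(=C)CCl | intermediate
3 | 10-acetoxycarvone | CC1=CC[C@H](CC1=O)C(=C)COC(C)=O | intermediate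
4 | 10-hydroxycarvone | CC1=CC[C@H](CC1=O)C(=C)CO | intermediate
5 | 10-(tert-butyldimethylsilyloxy)carvone | CC1=CC[C@H](CC1=O)C(=C)CO[Si](C)(C)C(C)(C)C | intermediate
6 | 6-trifluoroacetyl-10-(tert-butyldimethylsilyloxy)carvone (C6 epimers/enol) | CC1=CC[C@H](C(C(=O)C(F)(F)F)C1=O)C(=C)CO[Si](C)(C)C(C)(C)C | intermediate
7 | 6-diazo-10-(tert-butyldimethylsilyloxy)carvone | [N-]=[N+]=C1C(=O)C(C)=CC[C@H]1C(=C)CO[Si](C)(C)C(C)(C)C | intermediate
8 | methanol | CO | starting material
9 | ring-contracted alkenyl ketene (not isolated) | O=C=C1C(C)=CC[C@H]1C(=C)CO[Si](C)(C)C(C)(C)C | intermediate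
10 | ring-contracted cyclopentene methyl ester (1,5-cis drawn) | COC(=O)[C@H]1C(C)=CC[C@H]1C(=C)CO[Si](C)(C)C(C)(C)C | intermediate
11 | bis(alkylborane), drawn as RBH2 at C3 and at the side-chain CH2 (not isolated) | COC(=O)[C@H]1[C@@H](C)[C@H](B)C[C@H]1C(CB)CO[Si](C)(C)C(C)(C)C | intermediate
12 | hydroboration diol (C3 OH and side-chain CH2OH) | COC(=O)[C@H]1[C@@H](C)[C@H](O)C[C@H]1C(CO)CO[Si](C)(C)C(C)(C)C | intermediate
13 | bis-silyl ether C3 alcohol | COC(=O)[C@H]1[C@@H](C)[C@H](O)C[C@H]1C(CO[Si](C)(C)C(C)(C)C)CO[Si](C)(C)C(C)(C)C | intermediate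
14 | all-cis γ-keto ester | COC(=O)[C@H]1[C@@H](C)C(=O)C[C@H]1C(CO[Si](C)(C)C(C)(C)C)CO[Si](C)(C)C(C)(C)C | intermediate
15 | all-trans γ-keto ester | COC(=O)[C@@H]1[C@@H](C)C(=O)C[C@H]1C(CO[Si](C)(C)C(C)(C)C)CO[Si](C)(C)C(C)(C)C | intermediate
16 | hydroxy ester, C3 OH cis to CH3 | COC(=O)[C@@H]1[C@@H](C)[C@@H](O)C[C@H]1C(CO[Si](C)(C)C(C)(C)C)CO[Si](C)(C)C(C)(C)C | intermediate
17 | cyclopentane diol (CH2OH at C1, OH at C3) | OC[C@@H]1[C@@H](C)[C@@H](O)C[C@H]1C(CO[Si](C)(C)C(C)(C)C)CO[Si](C)(C)C(C)(C)C | intermediate
18 | oleuropein | C/C=C/1\[C@@H](C(=CO[C@H]1O[C@H]2[C@@H]([C@H]([C@@H]([C@H](O2)CO)O)O)O)C(=O)OC)CC(=O)OCCC3=CC(=C(C=C3)O)O | starting material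
19 | oleoside 11-methyl ester | C/C=C/1\[C@@H](C(=CO[C@H]1O[C@H]2[C@@H]([C@H]([C@@H]([C@H](O2)CO)O)O)O)C(=O)OC)CC(=O)O | intermediate
20 | pentakis(triethylsilyl) derivative of 19, silyl ester (not isolated) | C/C=C/1\[C@@H](C(=CO[C@H]1O[C@H]2[C@@H]([C@H]([C@@H]([C@H](O2)CO[Si](CC)(CC)CC)O[Si](CC)(CC)CC)O[Si](CC)(CC)CC)O[Si](CC)(CC)CC)C(=O)OC)CC(=O)O[Si](CC)(CC)CC | intermediate
21 | 2′,3′,4′,6′-tetra-O-triethylsilyl oleoside 11-methyl ester (free acid) | C/C=C/1\[C@@H](C(=CO[C@H]1O[C@H]2[C@@H]([C@H]([C@@H]([C@H](O2)CO[Si](CC)(CC)CC)O[Si](CC)(CC)CC)O[Si](CC)(CC)CC)O[Si](CC)(CC)CC)C(=O)OC)CC(=O)O | intermediate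
22 | bis(oleoside) ester of the cyclopentane core, sugars silylated, C3 inverted | C/C=C/1\[C@@H](C(=CO[C@H]1O[C@H]2[C@@H]([C@H]([C@@H]([C@H](O2)CO[Si](CC)(CC)CC)O[Si](CC)(CC)CC)O[Si](CC)(CC)CC)O[Si](CC)(CC)CC)C(=O)OC)CC(=O)OC[C@@H]3[C@@H](C)[C@H](OC(=O)C[C@@H]4C(C(=O)OC)=CO[C@@H](O[C@H]5[C@@H]([C@H]([C@@H]([C@H](O5)CO[Si](CC)(CC)CC)O[Si](CC)(CC)CC)O[Si](CC)(CC)CC)O[Si](CC)(CC)CC)/C4=C/C)C[C@H]3C(CO[Si](C)(C)C(C)(C)C)CO[Si](C)(C)C(C)(C)C | intermediate
23 | bis(dialdehyde) diester, bis(tert-butyldimethylsilyl) ether | C/C=C(/C=O)[C@@H](CC=O)CC(=O)OC[C@@H]1[C@@H](C)[C@H](OC(=O)C[C@H](CC=O)/C(C=O)=C\C)C[C@H]1C(CO[Si](C)(C)C(C)(C)C)CO[Si](C)(C)C(C)(C)C | intermediate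
24 | CNP0313563.1 | C/C=C(/C=O)[C@@H](CC=O)CC(=O)OC[C@@H]1[C@@H](C)[C@H](OC(=O)C[C@H](CC=O)/C(C=O)=C\C)C[C@H]1C(CO)CO | target

## Step count and risks

Total: 18 steps. Longest linear sequence: 16 steps (steps 1–13, then 16–18); the oleuropein branch contributes steps 14–15.

**Step 7.** After loss of N2 the carbene may undergo 1,2-hydride shift from C5 or O–H insertion with methanol instead of the alkenyl shift, and the dienol may ketonise at the γ-carbon to the conjugated ester. The fallback sets out from 5 and returns at 15; it makes the same C1–C2 bond by a Favorskii ring contraction. Alkaline H2O2 (NaOH, MeOH, 0 °C) epoxidises the enone of 5 to the 2,3-epoxy ketone F1. LiCl/AcOH in THF opens it to the 2-chloro-3-hydroxy ketone F2, and dihydropyran/PPTS gives the tetrahydropyranyl ether F3. NaOMe in MeOH then effects the Favorskii rearrangement (the C6 enolate displaces chloride at C2 and methoxide opens the cyclopropanone) to the cyclopentane methyl ester F4, which already carries the C3 oxygen. 9-BBN then NaBO3·4H2O on the side-chain alkene gives the primary alcohol F5, and TBSCl/imidazole gives the bis-silyl ether F6. PPTS in EtOH removes the tetrahydropyranyl group to give the C3 alcohol F7, Dess–Martin oxidation gives the keto ester F8, and NaOMe/MeOH equilibrates this to 15.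

**Step 16.** The hindered C3 alkoxyphosphonium ion may eliminate to a cyclopentene or be displaced too slowly by the bulky carboxylate, so the second esterification could stall or lose stereochemical fidelity. The fallback sets out from 16 and returns at 22; it separates inversion from acylation. Mitsunobu reaction of 16 with 4-nitrobenzoic acid (PPh3, DIAD, toluene) gives the inverted 4-nitrobenzoate F9. NaOMe/MeOH cleaves it to the C3-epimeric hydroxy ester F10, and LiAlH4 gives the C3-inverted diol F11. Double Steglich esterification with 21 (EDC·HCl, DMAP, CH2Cl2), which proceeds with retention, then gives 22.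

**Step 17.** Demethylation and decarboxylation may stop at one of the two units, the silylated sugar may slow collapse of the acetal, and the dialdehyde arms may degrade by aldol processes at 150 °C. The fallback sets out from 22 and returns at 24; it moves the cascade to the unprotected stage. HF·pyridine in THF/pyridine removes all ten silyl groups from 22 to give the free bis-glucoside F12. NaCl in wet DMSO at 150 °C is then applied to this substrate, which carries the sugar in the same free form as oleuropein, and should lead directly to 24 with loss of glucose.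

## Further compounds

F1 | step 7 | 2,3-epoxide of 5 (epoxide anti to the C5 side chain) | CC12OC1C[C@H](CC2=O)C(=C)CO[Si](C)(C)C(C)(C)C
F2 | step 7 | 2-chloro-3-hydroxy ketone from F1 | CC1(Cl)C(O)C[C@H](CC1=O)C(=C)CO[Si](C)(C)C(C)(C)C
F3 | step 7 | tetrahydropyranyl ether of F2 | CC1(Cl)C(OC2CCCCO2)C[C@H](CC1=O)C(=C)CO[Si](C)(C)C(C)(C)C
F4 | step 7 | Favorskii cyclopentane methyl ester with C3 tetrahydropyranyloxy group | COC(=O)C1C(C)C(OC2CCCCO2)C[C@H]1C(=C)CO[Si](C)(C)C(C)(C)C
F5 | step 7 | side-chain primary alcohol from F4 | COC(=O)C1C(C)C(OC2CCCCO2)C[C@H]1C(CO)CO[Si](C)(C)C(C)(C)C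
F6 | step 7 | bis-silyl ether of F5 | COC(=O)C1C(C)C(OC2CCCCO2)C[C@H]1C(CO[Si](C)(C)C(C)(C)C)CO[Si](C)(C)C(C)(C)C
F7 | step 7 | C3 alcohol, C1–C3 stereoisomer of 13 | COC(=O)C1C(C)C(O)C[C@H]1C(CO[Si](C)(C)C(C)(C)C)CO[Si](C)(C)C(C)(C)C
F8 | step 7 | keto ester, C1/C2 stereoisomer of 14 | COC(=O)C1C(C)C(=O)C[C@H]1C(CO[Si](C)(C)C(C)(C)C)CO[Si](C)(C)C(C)(C)C
F9 | step 16 | inverted C3 4-nitrobenzoate of 16 | COC(=O)[C@@H]1[C@@H](C)[C@H](OC(=O)c2ccc(cc2)[N+](=O)[O-])C[C@H]1C(CO[Si](C)(C)C(C)(C)C)CO[Si](C)(C)C(C)(C)C
F10 | step 16 | C3-epimeric hydroxy ester (OH down) | COC(=O)[C@@H]1[C@@H](C)[C@H](O)C[C@H]1C(CO[Si](C)(C)C(C)(C)C)CO[Si](C)(C)C(C)(C)C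
F11 | step 16 | C3-inverted diol | OC[C@@H]1[C@@H](C)[C@H](O)C[C@H]1C(CO[Si](C)(C)C(C)(C)C)CO[Si](C)(C)C(C)(C)C
F12 | step 17 | fully desilylated bis-glucoside of 22 | C/C=C/1\[C@@H](C(=CO[C@H]1O[C@H]2[C@@H]([C@H]([C@@H]([C@H](O2)CO)O)O)O)C(=O)OC)CC(=O)OC[C@@H]3[C@@H](C)[C@H](OC(=O)C[C@@H]4C(C(=O)OC)=CO[C@@H](O[C@H]5[C@@H]([C@H]([C@@H]([C@H](O5)CO)O)O)O)/C4=C/C)C[C@H]3C(CO)CO
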